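## Structural features

The target 19 is a 3,3''-biflavanone: two 2-arylchroman-4-one units, each a 5,7-dihydroxylated ring A fused to a pyranone ring C, joined by one bond between C3 and C3''. Ring B is 4-methoxyphenyl on the first unit and 4-hydroxyphenyl on the second, so the molecule is C2-symmetric except for one O-methyl group. The four stereocentres C2, C3, C3'' and C2'' stand in a row (2S,3R,3''R,2''S), each 2-aryl group trans to the C3–C3'' bond on its ring. Fragile points are the enolisable centres C3 and C3'', the benzylic aryl ether bonds O1–C2 and O1''–C2'' (they open by retro-oxa-Michael reaction under base and would scramble C2 and C2''), the electron-rich phloroglucinol rings, and the one methyl ether that must survive while five phenols are freed. The real difficulty is the hindered C3–C3'' bond between two stereocentres of an unsymmetrical dimer, to be made without enolate chemistry that endangers C2 and C2''. The key step exploits the 1,4-diketone C4(=O)–C3–C3''–C4''(=O), read as a cleaved cyclobutene C4=C4''–C3''–C3. Because C4 and C4'' each sit on a ring-A carbon (C4a, C4a'') whose ortho neighbour (C8a, C8a'') carries the ether oxygen leading to C2 (C2''), an alkyne C4≡C4'' and an alkene C3=C3'' are tied twice, in a 12-membered ring.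

## Logic of the disconnections

19 ⇒ 18. The five benzyl–oxygen bonds are cut. Benzyl ethers come off by neutral hydrogenolysis, which spares the methyl ether, the ketones and the base-sensitive stereocentres. The gain is that every earlier compound is a neutral, non-phenolic ether. The demand is that hydrogenolysis leaves the benzylic O1–C2 and O1''–C2'' ring bonds and the ketones alone.

18 ⇒ 16 (through 17). The two C=O bonds at C4 and C4'' are traced back to one C4=C4'' double bond. This turns the 1,4-diketone into a cyclobutene, so both carbonyl carbons enter at the alkyne oxidation level and no enolate is ever formed. All four stereocentres are already present in 16. The demand is a neutral oxidative cleavage that takes the strained stilbene-type alkene before the alkoxyarenes.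

16 ⇒ 15. The bonds C3–C4 and C3''–C4'' are cut in a retro-[2+2] sense. This opens the cyclobutene and both pyran rings at once and removes C3 and C3'' as stereocentres. What remains is a macrocycle that is C2-symmetric apart from one methyl/benzyl difference. The demand is that the excited alkyne adds across the ring to the alkene face fixed by C2 and C2''; this needs the (S,S) configuration together with the E-alkene.

15 ⇒ 14. The C3=C3'' double bond is cut. Each half then ends in a vinyl group, which is exactly what a branched-selective allylic etherification delivers. The gain is an acyclic tolane. The demand is that diene ring closure to a 12-membered ring beats enyne metathesis and oligomerisation.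

14 ⇒ 12 + 10 (through 13), and 12 ⇒ 9 + 11. The two aryl–alkyne bonds C4a–C4 and C4a''–C4'' are cut. Both ring A units are the same iodoarene, and coupling them one after the other to a two-carbon alkyne unit keeps the two halves distinct without statistics. The gain is two halves of equal size. The demand is that zerovalent palladium leaves the allylic aryl ethers untouched.

9 ⇒ 2 + 4, and 10 ⇒ 2 + 8. The bonds O1–C2 and O1''–C2'' are cut. Both stereocentres then come from one catalytic asymmetric reaction, with one phenol and one catalyst antipode, because both centres are S. The gain is achiral pieces. The demand is high branched selectivity and enantioselectivity with an ortho-iodinated aryloxide, and products that do not re-ionise.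

2 ⇒ 1; 4 ⇒ 3; 8 ⇒ 7 ⇒ 6 ⇒ 5. A C–I bond, two carbonate C–O bonds, one ester reduction and one C=C bond are cut. These are standard operations on commercial materials. The only demand is iodination ortho to the free hydroxyl of 1.

## Other disconnections considered

Alternative 1: The cut is at O1–C2 and O1''–C2'', back to the bis-dihydrochalcone A1. In the forward step, anodic oxidation (graphite, LiClO4/MeOH, 2,6-lutidine) or Ag2O would turn each 4-hydroxybenzyl arm into a p-quinone methide, and the neighbouring 2'-hydroxyl would add to it, closing both rings C to give A2.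
- In its favour: it is biomimetic and closes two rings in one operation. It needs no macrocycle and no noble metal, and A1 comes from simple acetophenone and aldehyde chemistry. Reversible addition to the quinone methide should settle each ring trans.
- Against it here: A2 carries two equivalent free 4'-phenols, whereas the target needs one of them methylated. A 4-methoxybenzyl arm cannot form the quinone methide, so the difference would have to come from a statistical mono-methylation. The only stereocentres of A1 are enolisable and come from an enolate coupling with no evident asymmetric version, so the single enantiomer would need a resolution. The 2'-hydroxyaryl ketone and methanol compete for oxidation and for the quinone methide.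
- Comparison: on structure it equals the chosen plan in forming both rings C at once and is weaker on the ring-B difference and on absolute configuration. On mechanism it is the better founded of the two, since oxa-Michael addition to a quinone methide is an ordinary polar step, though the double anodic version is itself untested. On step economy it is clearly better, at roughly half the length.

Alternative 2: The cut is at C3–C3'' plus a temporary C2–C2'' bond, back to two molecules of chalcone A3. In the forward step, Sc(OTf)3 with a chiral PyBox ligand and Ru(bpy)3(PF6)2 under visible light would dimerise A3 head to head to the all-trans cyclobutane A4.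
- In its favour: the C3–C3'' bond, its trans relation and its absolute configuration would be set in one catalytic step from a one-step chalcone. Lewis-acid-assisted enantioselective [2+2] photocycloaddition of 2'-hydroxychalcones is closer to precedent than step 11, and that is a point on which this alternative is the better.
- Against it here: the C2–C2'' bond must then be broken and two C–O bonds made. An oxidative fragmentation of the 1,2-diarylcyclobutane with phenol capture is unprecedented and competes with full cycloreversion to A3. C2 and C2'' are set only afterwards, under substrate control. A homodimer has two identical rings B, so the methyl/hydroxyl difference is again statistical.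
- Comparison: on structure it is better for the central bond and weaker for the ring-B difference. On mechanism it moves the unproven chemistry from the ring-forming step to the sacrificial-bond cleavage and does not remove it. On step economy it would be much shorter if that cleavage worked.

Alternative 3: The cut is at C2–C1' and C2''–C1''', back to the 3,3'-bichromone A5. In the forward step, Pd(OCOCF3)2 with a chiral pyridine-oxazoline ligand would add 4-methoxyphenylboronic acid and then 4-(benzyloxy)phenylboronic acid to the two chromone C2=C3 bonds, giving A6, which is identical with 18.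
- In its favour: it converges on the same late intermediate with the same last step. The two different rings B enter last from two different boronic acids, which in principle handles the unsymmetry as well as or better than the chosen plan. It is far shorter.
- Against it here: conjugate arylation is established for chromones that are unsubstituted at C3. A5 is an α-branched, trisubstituted acceptor in which insertion is slow. C3 and C3'' would be fixed only when the palladium enolate is protonated, so a base equilibration that risks ring opening would be needed. The first addition must stop cleanly at the mono-adduct of two identical chromone units. The second addition faces matched/mismatched control.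
- Comparison: on structure it is equal, since it ends at the same compound. On mechanism each bond formation is a known type but outside its proven substrate class, whereas the chosen plan sets C2 and C2'' by an established reaction and concentrates its risk in one step. On step economy Alternative 3 is the better.

Key step: step 11

## Remarks before the steps

Assumption: the (Sa,S,S) antipode of ligand L, O,O'-(1,1'-binaphthyl-2,2'-diyl) N,N-bis(1-phenylethyl)phosphoramidite, is taken to deliver the (S)-ethers 9 and 10; if the sense of induction is the reverse, its mirror image is used and nothing else changes.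

Structure check: 15 and 16 were compared atom by atom with 19 and need no correction. C2 and C2'' are S throughout. The arrangement at C3 and C3'' is the same in 16, 18 and 19; the descriptors read S in 16 and R in 18 and 19 only because C4 and C4'' change rank when they become carbonyl carbons.

Design changes: no base equilibration follows the cleavage, because the cycloaddition is expected to set C3 and C3'' directly and base would endanger C2 and C2''. The C-silyl group is removed in the flask of the second coupling. Ozone is dosed.

## Route

Step 1
Reactants: 1 3,5-bis(benzyloxy)phenol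
Product: 2 3,5-bis(benzyloxy)-2-iodophenol
Conditions: I2 (1.0 equiv), NaHCO3, THF/H2O, 0 °C
Reagents that add atoms: iodine, [I][I]
Why: Electrophilic aromatic iodination of the phenoxide; attack ortho to the free hydroxyl is expected because the position between the two benzyloxy groups is the more hindered, and one equivalent of iodine at 0 °C limits di-iodination.

Step 2
Reactants: 3 (E)-3-(4-methoxyphenyl)prop-2-en-1-ol
Product: 4 (E)-3-(4-methoxyphenyl)allyl methyl carbonate
Conditions: ClCO2Me, pyridine, CH2Cl2, 0 °C
Reagents that add atoms: methyl chloroformate, COC(=O)Cl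
Why: O-Acylation of a primary allylic alcohol with a chloroformate; the alkene geometry is not touched.

Step 3
Reactants: 5 4-(benzyloxy)benzaldehyde
Product: 6 ethyl (E)-3-[4-(benzyloxy)phenyl]acrylate
Conditions: (EtO)2P(O)CH2CO2Et, NaH, THF, 0 °C to rt
Reagents that add atoms: triethyl phosphonoacetate, CCOC(=O)CP(=O)(OCC)OCC
Why: Horner–Wadsworth–Emmons olefination; the stabilised phosphonate anion gives the E-alkene.

Step 4
Reactants: 6 ethyl (E)-3-[4-(benzyloxy)phenyl]acrylate
Product: 7 (E)-3-[4-(benzyloxy)phenyl]prop-2-en-1-ol
Conditions: iBu2AlH (2.2 equiv), CH2Cl2, −78 °C; aqueous Rochelle salt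
Reagents that add atoms: none
Why: 1,2-Reduction of a conjugated ester by the aluminium hydride at low temperature, which spares the alkene and the benzyl ether.

Step 5
Reactants: 7 (E)-3-[4-(benzyloxy)phenyl]prop-2-en-1-ol
Product: 8 (E)-3-[4-(benzyloxy)phenyl]allyl methyl carbonate
Conditions: ClCO2Me, pyridine, CH2Cl2, 0 °C
Reagents that add atoms: methyl chloroformate, COC(=O)Cl
Why: O-Acylation of the primary allylic alcohol, as in step 2.

Step 6
Reactants: 2 3,5-bis(benzyloxy)-2-iodophenol; 4 (E)-3-(4-methoxyphenyl)allyl methyl carbonate
Product: 9 1,5-bis(benzyloxy)-2-iodo-3-{[(1S)-1-(4-methoxyphenyl)prop-2-en-1-yl]oxy}benzene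
Conditions: 2, LiN(SiMe3)2 (1.0 equiv), THF, 0 °C; then 4 (1.3 equiv), [Ir(cod)Cl]2 (2 mol%), (Sa,S,S)-L (4 mol%), THF, rt to 40 °C
Reagents that add atoms: none
Why: Iridium-catalysed asymmetric allylic etherification; the lithium aryloxide attacks the substituted terminus of the allyliridium intermediate formed from the linear carbonate, which gives the branched ether, and the cyclometallated iridium–phosphoramidite catalyst sets C2 as S.

Step 7
Reactants: 2 3,5-bis(benzyloxy)-2-iodophenol; 8 (E)-3-[4-(benzyloxy)phenyl]allyl methyl carbonate
Product: 10 1,5-bis(benzyloxy)-3-({(1S)-1-[4-(benzyloxy)phenyl]prop-2-en-1-yl}oxy)-2-iodobenzene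
Conditions: 2, LiN(SiMe3)2 (1.0 equiv), THF, 0 °C; then 8 (1.3 equiv), [Ir(cod)Cl]2 (2 mol%), (Sa,S,S)-L (4 mol%), THF, rt to 40 °C
Reagents that add atoms: none
Why: The same iridium-catalysed asymmetric allylic etherification with the same catalyst antipode sets C2'' as S, as the C2 symmetry of the core requires.

Step 8
Reactants: 9 1,5-bis(benzyloxy)-2-iodo-3-{[(1S)-1-(4-methoxyphenyl)prop-2-en-1-yl]oxy}benzene; 11 ethynyltrimethylsilane
Product: 12 {[2,4-bis(benzyloxy)-6-{[(1S)-1-(4-methoxyphenyl)prop-2-en-1-yl]oxy}phenyl]ethynyl}trimethylsilane
Conditions: PdCl2(PPh3)2 (3 mol%), CuI (6 mol%), Et3N, THF, rt to 40 °C, degassed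
Reagents that add atoms: none
Why: Sonogashira coupling of the aryl iodide; transmetalation from the copper acetylide near room temperature should outrun insertion of the neighbouring vinyl group, and the tertiary amine offers no nucleophile for allylic substitution.

Step 9
Reactants: 12 {[2,4-bis(benzyloxy)-6-{[(1S)-1-(4-methoxyphenyl)prop-2-en-1-yl]oxy}phenyl]ethynyl}trimethylsilane; 10 1,5-bis(benzyloxy)-3-({(1S)-1-[4-(benzyloxy)phenyl]prop-2-en-1-yl}oxy)-2-iodobenzene
Product: 14 acyclic tolane diene (S,S)-1-[2,4-bis(benzyloxy)-6-{[1-(4-methoxyphenyl)prop-2-en-1-yl]oxy}phenyl]-2-[2,4-bis(benzyloxy)-6-({1-[4-(benzyloxy)phenyl]prop-2-en-1-yl}oxy)phenyl]ethyne, via terminal alkyne 13 (not isolated)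
Conditions: 12, Bu4NF (1.05 equiv), THF, 0 °C; then 10 (1.1 equiv), Pd(PPh3)4 (5 mol%), CuI (10 mol%), Et3N, rt to 40 °C, degassed
Reagents that add atoms: none
Why: Fluoride cleaves the C–Si bond and the terminal alkyne is coupled in the same flask (desilylative Sonogashira coupling); the slight excess of aryl iodide keeps zerovalent palladium engaged in oxidative addition and away from the allylic ethers.

Step 10
Reactants: 14 acyclic tolane diene
Product: 15 (2S,2''S,E)-macrocycle with the 12-membered ring C2–O1–C8a–C4a–C4≡C4''–C4a''–C8a''–O1''–C2''–C3''=C3 carrying 4-methoxyphenyl at C2 and 4-(benzyloxy)phenyl at C2'' and benzyloxy groups at C5 and C7 and C5'' and C7''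
Conditions: second-generation Grubbs catalyst RuCl2(=CHPh)(H2IMes)(PCy3) (10 mol%), CH2Cl2 (1 mM), 40 °C
Reagents that add atoms: none
Why: Ring-closing olefin metathesis with loss of ethylene; the rigid tolane holds both vinyl groups on one side, the alkyne flanked by four ortho oxygen substituents should be too hindered for enyne metathesis, and the E-alkene is expected as the less strained isomer under equilibrating conditions.

Step 11
Reactants: 15 (2S,2''S,E)-macrocycle
Product: 16 tetracyclic 1,2-diarylcyclobutene with the four-membered ring C4=C4''–C3''–C3 and both pyran rings closed, H3 trans to H2 and H3'' trans to H2'' and H3 trans to H3'' (descriptors 2S,3S,2''S,3''S)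
Conditions: thioxanthone (10 mol%), 405 nm LED, CH2Cl2 (2 mM), argon, 20 °C
Reagents that add atoms: none
Why: Proposed new method: triplet energy transfer from thioxanthone (triplet energy about 65 kcal/mol) to the hexaalkoxytolane (tolane itself about 62 kcal/mol), the only chromophore of 15 within reach, gives a triplet diarylalkyne that reacts as a 1,2-biradical; the closest known reaction type is the [2+2] photocycloaddition of diarylalkynes to alkenes that gives cyclobutenes, by direct or triplet-sensitised excitation, which has not been run across a macrocycle. C4 adds to C3 in a 6-exo-trig radical addition that closes the first pyran ring (C4, C4a, C8a, O1, C2, C3) through a chair-like transition state, and after intersystem crossing the 1,4-biradical (alkenyl at C4'', alkyl at C3'') collapses by radical recombination, which closes the cyclobutene and with it the second pyran ring (C4'', C4a'', C8a'', O1'', C2'', C3''). C3 is set by C2: in the reactive conformer the C2–H bond eclipses the alkene (least allylic strain), the C2–O1 bond stands perpendicular to it and the 4-methoxyphenyl group points away, so the tethered C4 arrives on the face that puts H3 trans to H2. C3'' is set by the E-alkene and by C2'': 15 is C2-symmetric about the axis through the midpoints of alkyne and alkene, so the same argument holds for the second half, and a biradical that rotated before closure would still favour the trans-cyclobutene, the only one in which the two ring A units can twist out of the cyclobutene plane in opposite senses and keep the 5- and 5''-benzyloxy groups apart. The selectivity needed is cycloaddition over reversion of the biradical (alkene isomerisation or loss of an aryloxyl radical by β-scission) and over intermolecular addition; the 12-membered ring secures it by holding the two π systems face to face at high dilution, and 405 nm light excites neither 15 nor its benzyl ethers directly. Oxygen is excluded because the sensitiser can also excite the cis-stilbene-type chromophore of 16.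

Step 12
Reactants: 16 tetracyclic 1,2-diarylcyclobutene
Product: 18 (2S,3R,2''S,3''R)-5,7,5'',7'',4'''-pentakis(benzyloxy)-4'-methoxy-3,3''-biflavanone, via ozonide 17 (not isolated)
Conditions: O3 (1.05 equiv, saturated CH2Cl2 solution), CH2Cl2, −78 °C; then PPh3, −78 °C to rt
Reagents that add atoms: ozone, [O-][O+]=O
Why: Ozonolysis of a strained tetrasubstituted 1,2-diarylcyclobutene, the known way from such cyclobutenes to 1,4-diaryl-1,4-diketones; with dosed ozone the alkene should react before the alkoxyarenes, and the neutral reductive work-up leaves C2, C3, C3'' and C2'' as set.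

Step 13
Reactants: 18 (2S,3R,2''S,3''R)-5,7,5'',7'',4'''-pentakis(benzyloxy)-4'-methoxy-3,3''-biflavanone
Product: 19 (2S,3R,2''S,3''R)-5,7,5'',7'',4'''-pentahydroxy-4'-methoxy-3,3''-biflavanone
Conditions: H2 (1 atm), Pd/C (10%), EtOAc/MeOH, rt
Reagents that add atoms: none
Why: Hydrogenolysis of five aryl benzyl ethers under neutral conditions; the aryl methyl ether, the electron-rich aryl ketones and the ring O1–C2 bonds are much slower to react, and no base is present to enolise C3 or C3''.

## Compound list

1 | 3,5-bis(benzyloxy)phenol | Oc1cc(OCc2ccccc2)cc(OCc2ccccc2)c1 | starting material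
2 | 3,5-bis(benzyloxy)-2-iodophenol | Oc1cc(OCc2ccccc2)cc(OCc2ccccc2)c1I | intermediate
3 | (E)-3-(4-methoxyphenyl)prop-2-en-1-ol | COc1ccc(/C=C/CO)cc1 | starting material
4 | (E)-3-(4-methoxyphenyl)allyl methyl carbonate | COC(=O)OC/C=C/c1ccc(OC)cc1 | intermediate
5 | 4-(benzyloxy)benzaldehyde | O=Cc1ccc(OCc2ccccc2)cc1 | starting material
6 | ethyl (E)-3-[4-(benzyloxy)phenyl]acrylate | CCOC(=O)/C=C/c1ccc(OCc2ccccc2)cc1 | intermediate
7 | (E)-3-[4-(benzyloxy)phenyl]prop-2-en-1-ol | OC/C=C/c1ccc(OCc2ccccc2)cc1 | intermediate
8 | (E)-3-[4-(benzyloxy)phenyl]allyl methyl carbonate | COC(=O)OC/C=C/c1ccc(OCc2ccccc2)cc1 | intermediate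
9 | 1,5-bis(benzyloxy)-2-iodo-3-{[(1S)-1-(4-methoxyphenyl)prop-2-en-1-yl]oxy}benzene | COc1ccc(cc1)[C@H](C=C)Oc1cc(OCc2ccccc2)cc(OCc2ccccc2)c1I | intermediate
10 | 1,5-bis(benzyloxy)-3-({(1S)-1-[4-(benzyloxy)phenyl]prop-2-en-1-yl}oxy)-2-iodobenzene | O(Cc1ccccc1)c1ccc(cc1)[C@H](C=C)Oc1cc(OCc2ccccc2)cc(OCc2ccccc2)c1I | intermediate
11 | ethynyltrimethylsilane | C#C[Si](C)(C)C | starting material
12 | {[2,4-bis(benzyloxy)-6-{[(1S)-1-(4-methoxyphenyl)prop-2-en-1-yl]oxy}phenyl]ethynyl}trimethylsilane | COc1ccc(cc1)[C@H](C=C)Oc1cc(OCc2ccccc2)cc(OCc2ccccc2)c1C#C[Si](C)(C)C | intermediate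
13 | 1,5-bis(benzyloxy)-2-ethynyl-3-{[(1S)-1-(4-methoxyphenyl)prop-2-en-1-yl]oxy}benzene (terminal alkyne, not isolated) | COc1ccc(cc1)[C@H](C=C)Oc1cc(OCc2ccccc2)cc(OCc2ccccc2)c1C#C | intermediate
14 | acyclic tolane diene, (S,S)-1-[2,4-bis(benzyloxy)-6-{[1-(4-methoxyphenyl)prop-2-en-1-yl]oxy}phenyl]-2-[2,4-bis(benzyloxy)-6-({1-[4-(benzyloxy)phenyl]prop-2-en-1-yl}oxy)phenyl]ethyne | COc1ccc(cc1)[C@H](C=C)Oc1cc(OCc2ccccc2)cc(OCc2ccccc2)c1C#Cc1c(OCc2ccccc2)cc(OCc2ccccc2)cc1O[C@H](c1ccc(OCc2ccccc2)cc1)C=C | intermediate
15 | (2S,2''S,E)-12-membered 2,2'-dioxytolane macrocycle bridged from O1 to O1'' by CH(4-methoxyphenyl)–CH=CH–CH[4-(benzyloxy)phenyl], benzyloxy at C5, C7, C5'', C7'' | COc1ccc(cc1)[C@H]1Oc2cc(OCc3ccccc3)cc(OCc3ccccc3)c2C#Cc2c(OCc3ccccc3)cc(OCc3ccccc3)cc2O[C@H](c2ccc(OCc3ccccc3)cc2)/C=C/1 | intermediate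
16 | tetracyclic 1,2-diarylcyclobutene (ring C4=C4''–C3''–C3, both pyran rings closed; H2/H3 trans, H3/H3'' trans, H3''/H2'' trans; 2S,3S,2''S,3''S) | COc1ccc(cc1)[C@H]1Oc2cc(OCc3ccccc3)cc(OCc3ccccc3)c2C2=C3c4c(OCc5ccccc5)cc(OCc5ccccc5)cc4O[C@H](c4ccc(OCc5ccccc5)cc4)[C@H]3[C@H]12 | intermediate
17 | bridged ozonide of 16 (C4 and C4'' joined by one O and by O–O; one of two near-equivalent bridge orientations drawn; not isolated) | COc1ccc([C@H]2Oc3cc(OCc4ccccc4)cc(OCc4ccccc4)c3[C@]7(OO8)[C@@H]2[C@H]2[C@@]8(O7)c3c(OCc4ccccc4)cc(OCc4ccccc4)cc3O[C@@H]2c2ccc(OCc3ccccc3)cc2)cc1 | intermediate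
18 | (2S,3R,2''S,3''R)-5,7,5'',7'',4'''-pentakis(benzyloxy)-4'-methoxy-3,3''-biflavanone | COc1ccc([C@H]2Oc3cc(OCc4ccccc4)cc(OCc4ccccc4)c3C(=O)[C@@H]2[C@H]2C(=O)c3c(OCc4ccccc4)cc(OCc4ccccc4)cc3O[C@@H]2c2ccc(OCc3ccccc3)cc2)cc1 | intermediate
19 | (2S,3R,2''S,3''R)-5,7,5'',7'',4'''-pentahydroxy-4'-methoxy-3,3''-biflavanone | COc1ccc([C@H]2Oc3cc(O)cc(O)c3C(=O)[C@@H]2[C@H]2C(=O)c3c(O)cc(O)cc3O[C@@H]2c2ccc(O)cc2)cc1 | target

## Step count and least certain steps

Total: 13 steps. Longest linear sequence: 9 steps (5 → 6 → 7 → 8 → 10 → 14 → 15 → 16 → 18 → 19; steps 3, 4, 5, 7, 9, 10, 11, 12, 13).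

Step 11 (key step, proposed new method).
- What may go wrong: the triplet alkyne may decay without adding. The 1,4-biradical may revert, which isomerises the alkene or expels an aryloxyl radical. The triplet sensitiser may abstract the doubly activated hydrogen at C2 or C2''. Secondary sensitisation may consume the cycloadduct. All of these stem from the fact that the transannular addition has to be faster than every unimolecular escape of a short-lived excited state.
- Fallback by known chemistry (sets out from 1, rejoins at 18): the C3–C3'' bond is made by a silicon-tethered oxidative enolate heterocoupling of two enantiopure flavanones. C-Acetylation of 1 ortho to the hydroxyl (Ac2O, BF3·OEt2) gives 1-[2,4-bis(benzyloxy)-6-hydroxyphenyl]ethanone F1. Condensation with N,N-dimethylformamide dimethyl acetal and acid-mediated ring closure give 5,7-bis(benzyloxy)chromone F2. Asymmetric conjugate addition catalysed by divalent palladium (Pd(OCOCF3)2, tBu-PyOx of the handedness that gives the S product, NH4PF6, wet 1,2-dichloroethane) of 4-methoxyphenylboronic acid gives (S)-5,7-bis(benzyloxy)-4'-methoxyflavanone F3, and that of 4-(benzyloxy)phenylboronic acid gives (S)-4',5,7-tris(benzyloxy)flavanone F4. The lithium enolate of F3 (LiN(iPr)2, THF, −78 °C) is silylated with excess Me2SiCl2 to the chlorodimethylsilyl enol ether F5, which with the lithium enolate of F4 gives the unsymmetrical dimethylsilyl bis-enol ether F6. Oxidation with (NH4)2Ce(NO3)6 and NaHCO3 in acetonitrile at −10 °C joins C3 to C3'' within the tether, each new centre trans to its 2-aryl group, and releases 18.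

Step 10.
- What may go wrong: the ruthenium carbene formed at one vinyl group may add across the alkyne (ring-closing enyne metathesis to a six-membered ring), which is kinetically easier than closure of a 12-membered ring if the steric shielding of the alkyne proves insufficient. Cross metathesis to oligomers and formation of the Z-alkene are further risks.
- Fallback (sets out from 9 and 10, rejoins at 15): the ring is closed at the alkyne, not the alkene. Cross metathesis of 10 with an excess of 9 (second-generation Grubbs catalyst, CH2Cl2, 40 °C; no alkyne is present) gives the (S,S,E)-1,4-diaryl-1,4-bis(2-iodoaryloxy)but-2-ene F7. A double Stille coupling of F7 with bis(tributylstannyl)acetylene (Pd(PPh3)4, toluene, high dilution) closes the macrocycle 15.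

Step 9 (and likewise step 8).
- What may go wrong: zerovalent palladium may ionise the branched 1-arylallyl aryl ethers, which scrambles them to linear cinnamyl ethers and erodes the configuration at C2 and C2''. After oxidative addition into 10 the arylpalladium may insert the neighbouring vinyl group (Heck cyclisation). Both pathways gain ground when the hindered, electron-rich iodide couples slowly.
- Fallback (sets out from 12 and 2, rejoins at 14): the second aryl–alkyne bond is made before the second ether. Acetylation of 2 (Ac2O, pyridine) gives 3,5-bis(benzyloxy)-2-iodophenyl acetate F8. 12 is desilylated separately (K2CO3, MeOH), and 13, isolated this time, is coupled with an excess of F8 (PdCl2(PPh3)2, CuI, Et3N, rt), which carries no allyl group, to the tolane acetate F9. Methanolysis (K2CO3, MeOH, rt) frees the tolane phenol F10. Its lithium aryloxide undergoes the iridium-catalysed etherification with 8 under the conditions of step 7 and gives 14.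

Step 7 (and likewise step 6).
- What may go wrong: the hindered ortho-iodinated aryloxide may attack slowly, and the electron-rich branched product may re-ionise on the catalyst, which lowers the branched-to-linear ratio and the enantiomeric purity.
- Fallback (sets out from 5 and 2, rejoins at 10; the other half would be made in the same way): the stereocentre is set by a propargylic substitution. Addition of ethynylmagnesium bromide to 5 and acetylation in the same flask (Ac2O) give racemic 1-[4-(benzyloxy)phenyl]prop-2-yn-1-yl acetate F11. Enantioselective propargylic etherification of 2 catalysed by monovalent copper (CuOTf·½C6H6, chiral PyBox ligand, iPr2NEt, MeOH, −20 °C), through a copper allenylidene, gives the (S)-propargyl aryl ether F12. Semi-hydrogenation (H2, Pd/CaCO3 poisoned with Pb(OAc)2, quinoline; Lindlar conditions) gives 10.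

Step 12.
- What may go wrong: ozone may attack the very electron-rich ring A units or the benzylic positions in competition with the alkene, because trialkoxyarenes are themselves reactive towards ozone. The hindered bridged ozonide may be reduced incompletely.
- Fallback (sets out from 16, rejoins at 18): the cleavage is done in two steps through a glycol. Dihydroxylation of the strained alkene (OsO4 catalytic, N-methylmorpholine N-oxide, acetone/H2O) gives the cis-4,4''-diol F13. Glycol cleavage with Pb(OAc)4 (CH2Cl2, 0 °C) gives 18.

## Further compounds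

F1 | step 11 | 1-[2,4-bis(benzyloxy)-6-hydroxyphenyl]ethanone | CC(=O)c1c(O)cc(OCc2ccccc2)cc1OCc1ccccc1
F2 | step 11 | 5,7-bis(benzyloxy)-4H-chromen-4-one | O=c1ccoc2cc(OCc3ccccc3)cc(OCc3ccccc3)c12
F3 | step 11 | (S)-5,7-bis(benzyloxy)-2-(4-methoxyphenyl)chroman-4-one | COc1ccc([C@H]2Oc3cc(OCc4ccccc4)cc(OCc4ccccc4)c3C(=O)C2)cc1
F4 | step 11 | (S)-5,7-bis(benzyloxy)-2-[4-(benzyloxy)phenyl]chroman-4-one | O(Cc1ccccc1)c1ccc([C@H]2Oc3cc(OCc4ccccc4)cc(OCc4ccccc4)c3C(=O)C2)cc1
F5 | step 11 | chlorodimethylsilyl enol ether of F3, (S)-5,7-bis(benzyloxy)-4-[(chlorodimethylsilyl)oxy]-2-(4-methoxyphenyl)-2H-chromene | COc1ccc([C@H]2Oc3cc(OCc4ccccc4)cc(OCc4ccccc4)c3C(O[Si](C)(C)Cl)=C2)cc1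
F6 | step 11 | unsymmetrical dimethylsilyl bis-enol ether of F3 and F4 (both 2S) | COc1ccc([C@H]2Oc3cc(OCc4ccccc4)cc(OCc4ccccc4)c3C(O[Si](C)(C)OC3=C[C@@H](c4ccc(OCc5ccccc5)cc4)Oc4cc(OCc5ccccc5)cc(OCc5ccccc5)c34)=C2)cc1
F7 | step 10 | (S,S,E)-1-(4-methoxyphenyl)-4-[4-(benzyloxy)phenyl]-1,4-bis[3,5-bis(benzyloxy)-2-iodophenoxy]but-2-ene | COc1ccc(cc1)[C@H](/C=C/[C@@H](c1ccc(OCc2ccccc2)cc1)Oc1cc(OCc2ccccc2)cc(OCc2ccccc2)c1I)Oc1cc(OCc2ccccc2)cc(OCc2ccccc2)c1I
F8 | step 9 | 3,5-bis(benzyloxy)-2-iodophenyl acetate | CC(=O)Oc1cc(OCc2ccccc2)cc(OCc2ccccc2)c1I
F9 | step 9 | tolane acetate, (S)-2-{[2,4-bis(benzyloxy)-6-{[1-(4-methoxyphenyl)prop-2-en-1-yl]oxy}phenyl]ethynyl}-3,5-bis(benzyloxy)phenyl acetate | COc1ccc(cc1)[C@H](C=C)Oc1cc(OCc2ccccc2)cc(OCc2ccccc2)c1C#Cc1c(OCc2ccccc2)cc(OCc2ccccc2)cc1OC(C)=O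
F10 | step 9 | tolane phenol, (S)-2-{[2,4-bis(benzyloxy)-6-{[1-(4-methoxyphenyl)prop-2-en-1-yl]oxy}phenyl]ethynyl}-3,5-bis(benzyloxy)phenol | COc1ccc(cc1)[C@H](C=C)Oc1cc(OCc2ccccc2)cc(OCc2ccccc2)c1C#Cc1c(OCc2ccccc2)cc(OCc2ccccc2)cc1O
F11 | step 7 | 1-[4-(benzyloxy)phenyl]prop-2-yn-1-yl acetate (racemic) | CC(=O)OC(C#C)c1ccc(OCc2ccccc2)cc1
F12 | step 7 | 1,5-bis(benzyloxy)-3-({(1S)-1-[4-(benzyloxy)phenyl]prop-2-yn-1-yl}oxy)-2-iodobenzene | O(Cc1ccccc1)c1ccc(cc1)[C@H](C#C)Oc1cc(OCc2ccccc2)cc(OCc2ccccc2)c1I
F13 | step 12 | cis-4,4''-diol of 16 (cyclobutane-1,2-diol; one of two near-equivalent faces drawn) | COc1ccc([C@H]2Oc3cc(OCc4ccccc4)cc(OCc4ccccc4)c3[C@@]7(O)[C@@H]2[C@H]2[C@@]7(O)c3c(OCc4ccccc4)cc(OCc4ccccc4)cc3O[C@@H]2c2ccc(OCc3ccccc3)cc2)cc1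
A1 | alternative 1 | (2S,3S)-2,3-bis(4-hydroxybenzyl)-1,4-bis[2-hydroxy-4,6-bis(methoxymethoxy)phenyl]butane-1,4-dione | O=C(c1c(O)cc(OCOC)cc1OCOC)[C@@H](Cc1ccc(O)cc1)[C@H](Cc1ccc(O)cc1)C(=O)c1c(O)cc(OCOC)cc1OCOC
A2 | alternative 1 | (2S,3R,2''S,3''R)-4',4'''-dihydroxy-5,7,5'',7''-tetrakis(methoxymethoxy)-3,3''-biflavanone | Oc1ccc([C@H]2Oc3cc(OCOC)cc(OCOC)c3C(=O)[C@@H]2[C@H]2C(=O)c3c(OCOC)cc(OCOC)cc3O[C@@H]2c2ccc(O)cc2)cc1
A3 | alternative 2 | (E)-3-[4-(benzyloxy)phenyl]-1-[2-hydroxy-4,6-bis(methoxymethoxy)phenyl]prop-2-en-1-one | O=C(/C=C/c1ccc(OCc2ccccc2)cc1)c1c(O)cc(OCOC)cc1OCOC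
A4 | alternative 2 | all-trans 1,2-bis[2-hydroxy-4,6-bis(methoxymethoxy)benzoyl]-3,4-bis[4-(benzyloxy)phenyl]cyclobutane | O=C(c1c(O)cc(OCOC)cc1OCOC)[C@H]1[C@H](c2ccc(OCc3ccccc3)cc2)[C@@H](c2ccc(OCc3ccccc3)cc2)[C@@H]1C(=O)c1c(O)cc(OCOC)cc1OCOC
A5 | alternative 3 | 5,7,5',7'-tetrakis(benzyloxy)-3,3'-bichromone | O=c1c(-c2coc3cc(OCc4ccccc4)cc(OCc4ccccc4)c3c2=O)coc2cc(OCc3ccccc3)cc(OCc3ccccc3)c12
A6 | alternative 3 | (2S,3R,2''S,3''R)-5,7,5'',7'',4'''-pentakis(benzyloxy)-4'-methoxy-3,3''-biflavanone (identical with 18) | COc1ccc([C@H]2Oc3cc(OCc4ccccc4)cc(OCc4ccccc4)c3C(=O)[C@@H]2[C@H]2C(=O)c3c(OCc4ccccc4)cc(OCc4ccccc4)cc3O[C@@H]2c2ccc(OCc3ccccc3)cc2)cc1
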